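**Quick number.** In this closed, stirred vessel at constant volume and one temperature, starting complex takes up incoming ligand. You asked for a quick figure for complex with two exchanged at the end of each run, with the hunch that its loss grows with incoming ligand, and we reckon along that line.

all flasks: starting complex 20 mM

| run | incoming ligand | remark | time |
|---|---|---|---|
| maple | 1.1 equiv | run made earlier |  |
| alder | 19 equiv | run made earlier |  |
| grey | 0.800 equiv |  | 50 min |
| teal | 1.50 equiv |  | 50 min |
| violet | 3.00 equiv |  | 50 min |
| blue | 6.00 equiv |  | 50 min |
| amber | 12.0 equiv |  | 50 min |

- maple (time / min: complex with two exchanged / %): 8.00: 9; 20.0: 13; 25.0: 17; 40.0: 24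
- alder (time / min: complex with two exchanged / %): 3.00: 57; 6.00: 41; 15.0: 10; 40.0: 0

(readings scatter by 1.5 percentage points)

- "hardly changes" means that all values lie within two and a half points (for a concentration: within two and a half percent of the largest)

* amount of complex with two exchanged at the end, in percent of the starting complex charged for grey, teal, violet, blue, amber, in this order
* the course of these numbers from the first flask to the last (falls all the way / rises all the way / rises, then falls / falls, then rises / hardly changes)

**Reading the loss.** In alder the readings of complex with two exchanged fall from 41% at 6.00 min to 10% at 15.0 min, while in maple they are still climbing to 24% at 40.0 min. We take the fast step as settled, with both exchanges done, so that F, the incoming ligand they leave free, is the charge less two equivalents, 340 mM in alder. In that excess the loss looks pseudo-first-order, and its rate divided by F gives the over-exchange constant k_o, the loss rate of complex with two exchanged per unit of free incoming ligand, read here as 0.461 L mol⁻¹ min⁻¹.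

**Our reckoning.** With F held constant through a run, the half-life of complex with two exchanged is then ln(2)/(k_o F). For violet this gives 75.2 min, longer than the run of 50 min, but blue gets 18.8 min and amber 7.52 min. Grey and teal are charged below two equivalents, so this count of F gives them no clock. Starting the clock at time zero, as if the whole charge stood as complex with two exchanged, we commit to 15.8% for blue and 0.994% for amber.

**The forecast.** It reads 15%, 31%, 50%, 23% and 1%, course "rises, then falls", saying of the high charges “over-reaction dominates”, and its blue figure stands higher than ours.

**The flasks.** The row comes out as 16.6%, 31.8%, 34.4%, 11.2% and 0.522%, and its course is "rises, then falls".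

    starting complex + incoming ligand → leaving ligand + complex with one exchanged (k = 0.0770 L mol⁻¹ s⁻¹)
    complex with one exchanged + incoming ligand → leaving ligand + complex with two exchanged (k = 0.0430 L mol⁻¹ s⁻¹)
    complex with two exchanged + incoming ligand → leaving ligand + complex with three exchanged (k = 0.00960 L mol⁻¹ s⁻¹)
    2 starting complex → self-condensation product (k = 0.110 L mol⁻¹ s⁻¹)

**The clock again.** Amber holds 88.9% complex with three exchanged at 50.0 min. Its incoming ligand at that time stands at 77.7% of its own charge, which is 186 mM, so k_o gives a half-life of 8.06 min. Starting from the 7.69% of complex with two exchanged that amber holds at 25.0 min, this clock leaves 0.896% at 50.0 min, and amber stands at 0.522%.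

(The data were generated by integration from invented constants; the scatter is artificial.)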